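## Analysis of the target

Target 14 is a deoxybenzoin built on a 2,2-dimethyl-2H-chromene: ring A is a pentasubstituted benzene, ring B the fused 2H-pyran, and a (4-methoxyphenyl)acetyl group is attached to ring A. With the chromene numbered O1, C2 (gem-dimethyl), C3=C4, C4a, C5, C6, C7, C8, C8a, ring A carries OMe at C5, the acyl group at C6, a free OH at C7 and hydrogen at C8. There is no stereocentre, and the only olefin outside the benzene rings is the endocyclic C3=C4 bond, so no stereochemical relationship has to be set. The sensitive sites are three: the C3=C4 bond, a styrene-type olefin conjugated with three ring oxygens (acid, electrophiles, hydrogenation); the CH2 group between the ketone and the anisyl ring (enolisable, open to autoxidation in base); and the C7 phenol chelated to the ketone. The difficulty is regiochemical: the three oxygens of ring A must end up as a pyran oxygen, a methyl ether and a free phenol, and the acyl group must stand at C6 between two oxygens and not at C8, which the same oxygens activate and which is less crowded. An electrophilic acylation of a 5,7-dioxygenated chromene would face that C6/C8 choice and would also expose the pyran olefin to Lewis acid. The strategy rests on the C6 carbonyl carbon: it is flanked by the C5 and C7 oxygens and bonded to a benzylic CH2, so the aryl–CO–CH2–aryl unit can be assembled from a C6 halide, carbon monoxide (10) and a benzyl metal, with the smallest possible carbon electrophile entering the crowded site. An ester at C8, inherited from the starting benzoate and removable by decarboxylation, leaves C6 as the only open ring position.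

## Retrosynthetic reasoning

**C8–H back to C8–CO2Me (14 ⇐ 13 ⇐ 12 ⇐ 11).** The hydrogen at C8 is traced back to a carboxyl group, through hydroxy acid 13 and its methoxymethyl-protected form 12 to methyl ester 11. The ester is chosen because it comes with the starting benzoate and blocks C8, so all ring chemistry is forced to the remaining positions. Its removal is favoured because the carboxyl carbon of 13 is ortho to two oxygens and para to the third. The forward sequence hydrolyses the hindered ester while the C7 oxygen is still protected, so that a neighbouring phenoxide does not deactivate the ester. Acid then unmasks the phenol and the resulting acid loses its carboxyl group on warming.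

**C6–CO and CO–CH2 (11 ⇐ 7 + 9 + 10).** Both bonds to the ketone carbon are cut at once, giving aryl iodide 7, benzylic zinc reagent 9 and carbon monoxide 10. A cut of only the C6–carbonyl bond would require a bulky acyl electrophile to reach a carbon flanked by two oxygens, or a hindered, basic aryl metal to attack an enolisable arylacetyl derivative. The three-component cut inserts the one-carbon unit first and lets the benzyl group arrive at a metal centre. The forward reaction must take up carbon monoxide before the two organic groups couple directly. The C7 phenol is masked so that it cannot quench 9 or trap an acylpalladium species.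

**O–CH2 of the protecting group (7 ⇐ 6).** Only the acetal on the C7 oxygen is removed, leading to iodophenol 6. The forward step must alkylate a hydroxyl that is chelated to the ester and flanked by iodine.

**C4–C4a and O1–C2 of ring B (6 ⇐ 3 + 4).** The pyran ring is opened to iodoresorcinol ester 3 and enal 4, a formal [3+3] union of a phenol with an α,β-unsaturated aldehyde. In 3 the future C6 carries iodine and the future C8 carries the ester, so a single ring C–H remains. The annulation can therefore occur at one carbon, in one direction and only once. The forward reaction is condensation at that carbon followed by oxa-6π ring closure.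

**C–I bond (3 ⇐ 2).** The iodine is introduced before ring B exists. In a chromene the C3=C4 olefin is conjugated through C4a with the oxygen at C7 and would compete with the ring for an electrophilic iodine source, whereas 2 has no olefin. Compound 2 is symmetric, so both open positions give the same product. The forward step only has to stop after one iodination.

**O–CH3 at the para oxygen (2 ⇐ 1).** The methyl ether is cut to give commercial triol 1. The ester differentiates the three hydroxyls: the para hydroxyl is the most acidic and is not engaged by the ester, while the two ortho hydroxyls are.

**C–Zn bond (9 ⇐ 8).** The zinc reagent is traced to commercial benzylic chloride 8 by direct metal insertion, which is compatible with the aryl methyl ether.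

## Alternatives that were turned down

**Alternative 1:** Ring A is cut at four bonds (C8–C8a, C5–C6, C7–C8, C4a–C5) to the dihydropyranyl diazoketone A1 and the siloxyalkyne A2. In the forward key step, irradiation of A1 causes a Wolff rearrangement to a vinylketene, which adds to A2 in a [2+2] sense. Heating then opens the cyclobutenone (4π), closes the dienylketene (6π) and, after tautomerisation, gives phenol A3.
- For: the connectivity of the cascade places all four substituents of ring A, with no blocking group and no decarboxylation. The C5 and C7 oxygens emerge already differentiated as a free hydroxyl and a silyl ether. On regiocontrol and oxygen differentiation this route is stronger than the chosen one.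
- Against: A3 is far from 14. The hindered C5 hydroxyl must be methylated, the 1,1-disubstituted olefin cleaved oxidatively to the ketone, the silyl ether removed and the chroman dehydrogenated to the chromene. That last oxidation must be done in a molecule whose doubly activated methylene and anisyl ring are at least as prone to hydride abstraction as C4. A1 and A2 are multi-step, sensitive compounds, and the enol ether of A1 must survive photolysis.
- Comparison: the chosen route has ring B at the correct oxidation level from the start, forms the ketone directly and begins from a commercial benzoate. It accepts one protecting group and one blocking ester in exchange.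

**Alternative 2:** Ring B is cut at C3–C4 and O1–C2 to the salicylaldehyde A4 and the alkenylboronic acid A5. In the forward key step a catalytic secondary amine condenses with the formyl group, the phenol-bound boronate delivers the 2-methylpropenyl group to that carbon, loss of the amine gives a vinyl ortho-quinone methide, and oxa-6π closure gives chromene A6.
- For: ring B closes last under mild conditions at a position fixed by the formyl group, and no phenol protection is needed. A6 is 11 without its acetal, so the endgame is one deprotection shorter. On protecting-group economy, and in avoiding a pressurised carbonylation, this route is as strong or stronger.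
- Against: the difficulty is moved into A4, a hexasubstituted benzene with three different carbonyl groups. Its preparation needs two successive electrophilic acylations of ester 2. The first must force the arylacetyl group between two oxygens of an ester-deactivated ring, and the second must formylate a ring that already carries two acceptors. In the key step the second chelated hydroxyl of A4 can sequester A5 unproductively, and the formyl carbon sits on a strongly electron-poor, crowded ring.
- Comparison: the step count is similar. The chosen route introduces the acyl carbon under neutral, non-electrophilic conditions at a position fixed by the C–I bond, and builds ring B by the classical enal annulation when only one position can react.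

**Alternative 3:** Ring A is cut at C4a–C5 and C6–C7 to the ketene silyl acetal diene A7 and the methoxy-ynone A8. In the forward key step the nucleophilic diene terminus (the future C4a) attacks the methoxy-bearing alkyne carbon and the acetal carbon closes onto the acyl-bearing carbon in a [4+2] sense. Loss of methanol and of the silyl group then aromatises the ring to chroman A9.
- For: this is the most convergent route. The ketone, the C5 methyl ether and the C7 hydroxyl arrive in one step, placed by the polarity of the partners, with no protecting group and no blocking ester. In convergence and oxygen differentiation it is stronger than the chosen route.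
- Against: A9 is a chroman. Reaching 14 requires dehydrogenation at C3–C4 beside a free phenol, while the methylene between the ketone and the anisyl ring is an equally good site for oxidation. A8 is an acyl ynol ether, strongly electrophilic and prone to hydration and oligomerisation. A7 is a hydrolytically labile, cross-conjugated ketene acetal that must be formed regioselectively from a β,γ-unsaturated ester. The cycloaddition must also engage the trisubstituted endocyclic enol ether as a diene terminus.
- Comparison: the chosen route has the chromene olefin in place before the sensitive methylene exists and runs through stable, isolable intermediates. It pays with a few functional-group steps.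

Key step: step 6

Remark: 9 is prepared and used as a titrated THF solution of its LiCl complex. It is numbered as an intermediate, and carbon monoxide 10 is counted as a starting material.

## Route

Step 1
Reactants: 1 methyl 2,4,6-trihydroxybenzoate
Product: 2 methyl 2,6-dihydroxy-4-methoxybenzoate
Conditions: Me2SO4 (1.0 equiv), K2CO3 (1.0 equiv), acetone, 0 °C to rt
Reagents that add atoms: dimethyl sulfate, COS(=O)(=O)OC
Why: Williamson O-methylation; the hydroxyl para to the ester is the most acidic and is not engaged by the ester, so with one equivalent of base and alkylating agent its phenoxide should form and react first, leaving the two ortho hydroxyls.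

Step 2
Reactants: 2 methyl 2,6-dihydroxy-4-methoxybenzoate
Product: 3 methyl 2,6-dihydroxy-3-iodo-4-methoxybenzoate
Conditions: NIS (1.0 equiv, in portions), TFA (10 mol %), MeCN, 0 °C
Reagents that add atoms: N-iodosuccinimide, O=C1CCC(=O)N1I
Why: Electrophilic aromatic iodination; the two open positions are equivalent by symmetry and each is ortho to a hydroxyl, ortho to the methoxy group and para to the other hydroxyl. Limiting the reagent and the slight deactivation by the first iodine should keep a second iodination minor, and unreacted 2 can be recycled.

Step 3
Reactants: 3 methyl 2,6-dihydroxy-3-iodo-4-methoxybenzoate; 4 3-methyl-2-butenal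
Product: 6 methyl 7-hydroxy-6-iodo-5-methoxy-2,2-dimethyl-2H-chromene-8-carboxylate, via ortho-quinone methide 5 (not isolated)
Conditions: 4 (2 equiv), pyridine, 115 °C
Reagents that add atoms: none
Why: Pyridine-mediated chromene annulation of a phenol with an enal: aldol-type condensation at the single free ring carbon, dehydration to quinone methide 5 and oxa-6π electrocyclisation. Because iodine and the ester occupy the other positions, ring B can form only here, only towards the adjacent hydroxyl and only once, so an excess of 4 can be used.

Step 4
Reactants: 6 methyl 7-hydroxy-6-iodo-5-methoxy-2,2-dimethyl-2H-chromene-8-carboxylate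
Product: 7 methyl 6-iodo-5-methoxy-7-(methoxymethoxy)-2,2-dimethyl-2H-chromene-8-carboxylate
Conditions: NaH (1.3 equiv), MOMCl (1.5 equiv), DMF, 0 °C to rt
Reagents that add atoms: chloromethyl methyl ether, COCCl
Why: O-alkylation of the sodium phenoxide with a small, very reactive α-chloro ether; full deprotonation is used because the hydroxyl is chelated to the ester and flanked by iodine.

Step 5
Reactants: 8 4-methoxybenzyl chloride
Product: 9 (4-methoxybenzyl)zinc chloride
Conditions: Zn dust (1.5 equiv), LiCl (1.5 equiv), THF, 25 °C
Reagents that add atoms: zinc, [Zn]
Why: Direct oxidative insertion of zinc into the benzylic C–Cl bond; LiCl takes the organozinc into solution and keeps the metal surface active, and the mild temperature limits Wurtz homocoupling.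

Step 6
Reactants: 7 methyl 6-iodo-5-methoxy-7-(methoxymethoxy)-2,2-dimethyl-2H-chromene-8-carboxylate; 9 (4-methoxybenzyl)zinc chloride; 10 carbon monoxide
Product: 11 methyl 5-methoxy-7-(methoxymethoxy)-6-[2-(4-methoxyphenyl)acetyl]-2,2-dimethyl-2H-chromene-8-carboxylate
Conditions: Pd(PPh3)4 (5 mol %), CO (5 bar), THF, 50 °C, 9 (1.5 equiv) added slowly
Reagents that add atoms: none
Why: Oxidative addition of the C6–I bond of 7 to zerovalent palladium gives an arylpalladium iodide whose metal sits between the C5 methoxy and C7 methoxymethoxy oxygens; CO coordinates and the aryl group migrates onto it to give the aroylpalladium iodide. Transmetalation from 9 places the 4-methoxybenzyl group on palladium, and reductive elimination forms the carbonyl–CH2 bond, releasing 11 and the zerovalent catalyst. The closest known reaction type is the palladium-catalysed carbonylative Negishi coupling of aryl iodides with benzylic zinc halides, an established ketone synthesis. Two skeletal bonds are formed (C6–carbonyl and carbonyl–CH2); no ring closes and no stereocentre is created. The selectivity needed is carbonylative against direct coupling: the two ortho oxygen substituents slow transmetalation and reductive elimination at the crowded arylpalladium centre, CO pressure and slow addition of 9 keep dissolved CO in excess over the zinc reagent, and a benzylpalladium formed early can still insert CO and give the same ketone. Site selectivity needs no control, because C6 carries the only carbon–halogen bond. The benzylic zinc reagent should not add to the hindered C8 ester, the acetal or the C3=C4 olefin at 50 °C, and the masked phenol can neither quench 9 nor capture the aroylpalladium as an aryl ester.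

Step 7
Reactants: 11 methyl 5-methoxy-7-(methoxymethoxy)-6-[2-(4-methoxyphenyl)acetyl]-2,2-dimethyl-2H-chromene-8-carboxylate
Product: 12 5-methoxy-7-(methoxymethoxy)-6-[2-(4-methoxyphenyl)acetyl]-2,2-dimethyl-2H-chromene-8-carboxylic acid
Conditions: KOH (10 equiv), EtOH–H2O (3:1), 80 °C, argon; then 1 M HCl to pH 4, 0 °C
Reagents that add atoms: potassium hydroxide, [K+].[OH-]
Why: Saponification of a 2,6-dialkoxybenzoate; with the C7 oxygen still protected there is no ortho phenoxide to deactivate the ester, and the acetal, the chromene and the reversibly enolised ketone tolerate hot alkali once oxygen is excluded. Cold, mild acidification gives the acid without cleaving the acetal.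

Step 8
Reactants: 12 5-methoxy-7-(methoxymethoxy)-6-[2-(4-methoxyphenyl)acetyl]-2,2-dimethyl-2H-chromene-8-carboxylic acid
Product: 14 1-(7-hydroxy-5-methoxy-2,2-dimethyl-2H-chromen-6-yl)-2-(4-methoxyphenyl)ethan-1-one, via hydroxy acid 13 (not isolated)
Conditions: HCl (1.25 M in MeOH), 45 °C; then evaporation, DMF, 100 °C
Reagents that add atoms: none
Why: Acid-catalysed acetal exchange transfers the methoxymethyl group to methanol; the hindered acid does not esterify under these conditions. In hydroxy acid 13 the carboxyl-bearing C8 is ortho to two oxygens and para to the third, so ipso protonation gives a keto tautomer that is a β-keto acid and should lose CO2 on warming (thermal decarboxylation of a 2,4,6-trioxygenated benzoic acid).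

## Compound list

1 | methyl 2,4,6-trihydroxybenzoate | COC(=O)c1c(O)cc(O)cc1O | starting material
2 | methyl 2,6-dihydroxy-4-methoxybenzoate | COC(=O)c1c(O)cc(OC)cc1O | intermediate
3 | methyl 2,6-dihydroxy-3-iodo-4-methoxybenzoate | COC(=O)c1c(O)c(I)c(OC)cc1O | intermediate
4 | 3-methyl-2-butenal | CC(C)=CC=O | starting material
5 | methyl 2-hydroxy-3-iodo-4-methoxy-5-(3-methylbut-2-en-1-ylidene)-6-oxocyclohexa-1,3-diene-1-carboxylate (ortho-quinone methide, not isolated) | COC(=O)C1=C(O)C(I)=C(OC)C(=CC=C(C)C)C1=O | intermediate
6 | methyl 7-hydroxy-6-iodo-5-methoxy-2,2-dimethyl-2H-chromene-8-carboxylate | COC(=O)c1c(O)c(I)c(OC)c2C=CC(C)(C)Oc12 | intermediate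
7 | methyl 6-iodo-5-methoxy-7-(methoxymethoxy)-2,2-dimethyl-2H-chromene-8-carboxylate | COC(=O)c1c(OCOC)c(I)c(OC)c2C=CC(C)(C)Oc12 | intermediate
8 | 4-methoxybenzyl chloride | COc1ccc(CCl)cc1 | starting material
9 | (4-methoxybenzyl)zinc chloride | COc1ccc(C[Zn]Cl)cc1 | intermediate
10 | carbon monoxide | [C-]#[O+] | starting material
11 | methyl 5-methoxy-7-(methoxymethoxy)-6-[2-(4-methoxyphenyl)acetyl]-2,2-dimethyl-2H-chromene-8-carboxylate | COC(=O)c1c(OCOC)c(C(=O)Cc2ccc(OC)cc2)c(OC)c2C=CC(C)(C)Oc12 | intermediate
12 | 5-methoxy-7-(methoxymethoxy)-6-[2-(4-methoxyphenyl)acetyl]-2,2-dimethyl-2H-chromene-8-carboxylic acid | OC(=O)c1c(OCOC)c(C(=O)Cc2ccc(OC)cc2)c(OC)c2C=CC(C)(C)Oc12 | intermediate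
13 | 7-hydroxy-5-methoxy-6-[2-(4-methoxyphenyl)acetyl]-2,2-dimethyl-2H-chromene-8-carboxylic acid (not isolated) | OC(=O)c1c(O)c(C(=O)Cc2ccc(OC)cc2)c(OC)c2C=CC(C)(C)Oc12 | intermediate
14 | 1-(7-hydroxy-5-methoxy-2,2-dimethyl-2H-chromen-6-yl)-2-(4-methoxyphenyl)ethan-1-one | COc1ccc(CC(=O)c2c(O)cc3c(c2OC)C=CC(C)(C)O3)cc1 | target

## Step count and least certain steps

Total step count: 8. Longest linear sequence: 7 steps (1 → 2 → 3 → 6 → 7 → 11 → 12 → 14; steps 1–4 and 6–8). Step 5 is a one-step side branch.

**Step 6 (key step).** The most likely failures are three: direct coupling without uptake of CO, if transmetalation outruns CO insertion; reduction of the C–I bond; and slow oxidative addition, because CO saturates the catalyst and the iodide is electron-rich and doubly ortho-substituted. The fallback sets out from 7 and introduces the carbon in two stages.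
- Iodine–magnesium exchange (i-PrMgCl·LiCl, THF, −40 °C; the hindered ester is tolerated) gives methyl 6-(chloromagnesio)-5-methoxy-7-(methoxymethoxy)-2,2-dimethyl-2H-chromene-8-carboxylate F1.
- F1 is trapped with DMF to give methyl 6-formyl-5-methoxy-7-(methoxymethoxy)-2,2-dimethyl-2H-chromene-8-carboxylate F2.
- Addition of 9 to the aldehyde (THF, 25 °C) gives racemic methyl 6-[1-hydroxy-2-(4-methoxyphenyl)ethyl]-5-methoxy-7-(methoxymethoxy)-2,2-dimethyl-2H-chromene-8-carboxylate F3.
- Oxidation with Dess–Martin periodinane (NaHCO3, CH2Cl2) removes the stereocentre and returns to the route at 11.

**Step 2.** Over-iodination at the second, equivalent position, or incomplete conversion, would lower the throughput, since the first iodine deactivates the ring only slightly. The fallback sets out from 2 and reverses the order of events. Annulation with 4 (1 equiv, pyridine, 115 °C) goes through methyl 2-hydroxy-4-methoxy-5-(3-methylbut-2-en-1-ylidene)-6-oxocyclohexa-1,3-diene-1-carboxylate F4 (not isolated) to methyl 7-hydroxy-5-methoxy-2,2-dimethyl-2H-chromene-8-carboxylate F5. Iodination of its single remaining ring C–H (NIS, DMF, 0 °C) returns to the route at 6. That order cannot over-iodinate, but it risks a second annulation and competition from the pyran olefin for the electrophile.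

**Step 3.** Slow condensation is the risk: the reacting carbon lies between a methoxy and a hydroxyl group on a ring deactivated by the ester and the iodine, and the enal can be consumed by self-condensation in the meantime. The fallback sets out from 3 and builds ring B by aromatic Claisen chemistry. O-Alkylation of the less hindered hydroxyl (3-chloro-3-methylbut-1-yne, K2CO3, KI, CuI cat., acetone, reflux) gives methyl 2-hydroxy-3-iodo-4-methoxy-6-[(2-methylbut-3-yn-2-yl)oxy]benzoate F6. Heating F6 in xylene (140 °C) brings about Claisen rearrangement to the free ortho carbon and a 1,5-hydrogen shift into quinone methide 5, which closes to 6.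

**Step 7.** Incomplete hydrolysis is likely, because hydroxide must reach a twisted ester carbonyl with two ortho substituents. Prolonged heating in base also increases the chance of oxidation at the benzylic methylene. The fallback sets out from 11 and attacks the methyl carbon instead of the carbonyl carbon: LiI in pyridine at 115 °C cleaves the O–CH3 bond by SN2 displacement, and acidification returns to the route at 12. No new compound is made.

**Step 8.** Acid-promoted addition to the C3=C4 olefin during acetal cleavage is one risk. Sluggish loss of CO2 is the other, because the acyl group lowers the basicity of the ring carbon that must be protonated. The fallback sets out from 12 and separates the two events. Protodecarboxylation with the acetal still in place (Ag2CO3 10 mol %, AcOH 5 mol %, DMSO, 120 °C) gives 1-[5-methoxy-7-(methoxymethoxy)-2,2-dimethyl-2H-chromen-6-yl]-2-(4-methoxyphenyl)ethan-1-one F7. Brief acetal exchange at room temperature (dilute HCl in MeOH, 20 °C), with no heating in acid, then gives 14.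

## Further compounds

F1 | step 6 | methyl 6-(chloromagnesio)-5-methoxy-7-(methoxymethoxy)-2,2-dimethyl-2H-chromene-8-carboxylate | COC(=O)c1c(OCOC)c([Mg]Cl)c(OC)c2C=CC(C)(C)Oc12
F2 | step 6 | methyl 6-formyl-5-methoxy-7-(methoxymethoxy)-2,2-dimethyl-2H-chromene-8-carboxylate | COC(=O)c1c(OCOC)c(C=O)c(OC)c2C=CC(C)(C)Oc12
F3 | step 6 | methyl 6-[1-hydroxy-2-(4-methoxyphenyl)ethyl]-5-methoxy-7-(methoxymethoxy)-2,2-dimethyl-2H-chromene-8-carboxylate (racemic) | COC(=O)c1c(OCOC)c(C(O)Cc2ccc(OC)cc2)c(OC)c2C=CC(C)(C)Oc12
F4 | step 2 | methyl 2-hydroxy-4-methoxy-5-(3-methylbut-2-en-1-ylidene)-6-oxocyclohexa-1,3-diene-1-carboxylate | COC(=O)C1=C(O)C=C(OC)C(=CC=C(C)C)C1=O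
F5 | step 2 | methyl 7-hydroxy-5-methoxy-2,2-dimethyl-2H-chromene-8-carboxylate | COC(=O)c1c(O)cc(OC)c2C=CC(C)(C)Oc12
F6 | step 3 | methyl 2-hydroxy-3-iodo-4-methoxy-6-[(2-methylbut-3-yn-2-yl)oxy]benzoate | COC(=O)c1c(O)c(I)c(OC)cc1OC(C)(C)C#C
F0 | step 7 | none | none
F7 | step 8 | 1-[5-methoxy-7-(methoxymethoxy)-2,2-dimethyl-2H-chromen-6-yl]-2-(4-methoxyphenyl)ethan-1-one | COCOc1cc2OC(C)(C)C=Cc2c(OC)c1C(=O)Cc1ccc(OC)cc1
A1 | alternative 1 | 2-diazo-1-(2,2-dimethyl-3,4-dihydro-2H-pyran-6-yl)ethan-1-one | [N-]=[N+]=CC(=O)C1=CCCC(C)(C)O1
A2 | alternative 1 | {[4-(4-methoxyphenyl)-3-methylidenebut-1-yn-1-yl]oxy}tri(propan-2-yl)silane | C=C(Cc1ccc(OC)cc1)C#CO[Si](C(C)C)(C(C)C)C(C)C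
A3 | alternative 1 | 6-[3-(4-methoxyphenyl)prop-1-en-2-yl]-2,2-dimethyl-7-(triisopropylsilyloxy)chroman-5-ol | C=C(Cc1ccc(OC)cc1)c1c(O)c2CCC(C)(C)Oc2cc1O[Si](C(C)C)(C(C)C)C(C)C
A4 | alternative 2 | methyl 3-formyl-2,6-dihydroxy-4-methoxy-5-[2-(4-methoxyphenyl)acetyl]benzoate | COC(=O)c1c(O)c(C=O)c(OC)c(C(=O)Cc2ccc(OC)cc2)c1O
A5 | alternative 2 | (2-methylprop-1-en-1-yl)boronic acid | CC(C)=CB(O)O
A6 | alternative 2 | methyl 7-hydroxy-5-methoxy-6-[2-(4-methoxyphenyl)acetyl]-2,2-dimethyl-2H-chromene-8-carboxylate | COC(=O)c1c(O)c(C(=O)Cc2ccc(OC)cc2)c(OC)c2C=CC(C)(C)Oc12
A7 | alternative 3 | tert-butyl{[2-(2,2-dimethyl-3,4-dihydro-2H-pyran-6-yl)-1-methoxyethenyl]oxy}dimethylsilane | COC(O[Si](C)(C)C(C)(C)C)=CC1=CCCC(C)(C)O1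
A8 | alternative 3 | 4-methoxy-1-(4-methoxyphenyl)but-3-yn-2-one | COC#CC(=O)Cc1ccc(OC)cc1
A9 | alternative 3 | 1-(7-hydroxy-5-methoxy-2,2-dimethylchroman-6-yl)-2-(4-methoxyphenyl)ethan-1-one | COc1ccc(CC(=O)c2c(O)cc3OC(C)(C)CCc3c2OC)cc1
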